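**Retrosynthetic overview**

1. Numbering: C1 (methyl-bearing fusion carbon), C2/C3 (CH2), C4 (O-acyl, isopropyl), C5 (fusion CH), C6 (CHOH), C7 (CH2), C8(Me)–C9 (epoxide), C10 (CH2); β is the face of the C1 methyl. The strategy rests on the seven-membered ring C1–C5–C6–C7–C8–C9–C10, whose C7–C8(Me)=C9–C10 segment is an isoprene unit spanning C6 and quaternary C1.
2. Key disconnection: C6–C7 and C1–C10, formed by rhodium-carbene cyclopropanation of isoprene with cyclopentenyl diazoacetate 6 and Cope rearrangement of the cis-divinylcyclopropane (formal [4+3]).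
3. Before: the five-membered ring is made first (Stetter 1,4-diketone synthesis, aldol cyclodehydration), then diazo transfer.
4. After: conjugate reduction sets the trans ring fusion, isopropyl addition with lactonisation sets C4, and the ester carbon on C6 is excised (enolate hydroxylation, LiAlH4, NaIO4) to leave the C6 ketone.
5. End: anti reduction to the 6α-alcohol, hydroxyl-directed epoxidation of C8=C9, acylation of O4 with silyl-protected vanilloyl chloride, desilylation; ring order is five-membered ring, seven-membered ring, epoxide.

Key step: step 4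

Assumption: the C6 configuration drawn for 10, 11, 12, 14 and 15 (carbonyl carbon β) is the one that allows lactone closure, but it does not affect the outcome because C6 becomes the trigonal ketone carbon of 16.

**Route**

Step 1
Reactants: 1 methyl 4-oxobutanoate; 2 but-3-en-2-one
Product: 3 methyl 4,7-dioxooctanoate
Conditions: 3-benzyl-5-(2-hydroxyethyl)-4-methylthiazolium chloride (10 mol%), Et3N, 1,4-dioxane, 80 °C
Reagents that add atoms: none
Why: Stetter reaction, in which the thiazolium carbene turns the aldehyde into an acyl anion equivalent that adds 1,4 to the enone and gives the 1,4-diketone directly; no stereocentre is formed.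

Step 2
Reactants: 3 methyl 4,7-dioxooctanoate
Product: 5 methyl 2-(2-methyl-5-oxocyclopent-1-en-1-yl)acetate, via aldol adduct 4 (not isolated)
Conditions: NaOMe (0.3 equiv), MeOH, 65 °C
Reagents that add atoms: none
Why: intramolecular aldol condensation of a 2,5-diketone (the closure used for jasmone-type cyclopentenones), which should give the more substituted, tetrasubstituted enone, while methoxide in methanol makes ester exchange degenerate.

Step 3
Reactants: 5 methyl 2-(2-methyl-5-oxocyclopent-1-en-1-yl)acetate
Product: 6 methyl 2-diazo-2-(2-methyl-5-oxocyclopent-1-en-1-yl)acetate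
Conditions: p-ABSA, DBU, MeCN, 0 °C to rt
Reagents that add atoms: 4-acetamidobenzenesulfonyl azide (p-ABSA), CC(=O)Nc1ccc(cc1)S(=O)(=O)N=[N+]=[N-]
Why: Regitz diazo transfer to the ester α-CH2, which is allylic and the most acidic position that can hold a diazo group; this is the standard route from β,γ-unsaturated esters to vinyldiazoacetates, and unactivated ketone α-positions do not accept the diazo group under these conditions.

Step 4
Reactants: 6 methyl 2-diazo-2-(2-methyl-5-oxocyclopent-1-en-1-yl)acetate; 7 isoprene
Product: 9 methyl (8aR)-6,8a-dimethyl-3-oxo-1,2,3,5,8,8a-hexahydroazulene-4-carboxylate, via cis-divinylcyclopropane 8 (not isolated)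
Conditions: Rh2(R-DOSP)4 (1 mol%; DOSP = N-(4-dodecylphenylsulfonyl)prolinate), 7 (10 equiv), 2,2-dimethylbutane/PhCF3, −40 °C to rt, slow addition of 6; then PhMe, 110 °C
Reagents that add atoms: none
Why: Rh2(R-DOSP)4 takes N2 from 6 and the rhodium-bound vinylcarbene cyclopropanates the methyl-bearing alkene of isoprene to give cis-divinylcyclopropane 8 (new bonds C6–C7 and C6–C8), which on heating undergoes a boat [3,3] sigmatropic (Cope) shift that forms C1–C10 and breaks C6–C8; the closest known reaction type is the dirhodium prolinate-catalysed tandem cyclopropanation/Cope rearrangement of vinyldiazoacetates with 1,3-dienes (formal [4+3] cycloaddition). The seven-membered ring is closed by this concerted, strain-releasing expansion of the three-membered ring, with the cyclopentene C5=C1 bond and the isoprene vinyl group as the two π components. The only stereocentre of 9, quaternary C1, is set by transfer of the cyclopropane configuration through the boat transition state, and that configuration is set by the chiral prolinate ligands; the R catalyst is chosen because it should give (1S,2R)-8 and hence (R)-C1. The step needs attack on the methyl-bearing alkene, a cis arrangement of the two vinyl groups and one carbene face: the first is favoured because attack by the CH2 terminus places the developing positive charge on a tertiary allylic carbon, the second because the π substituent of an alkene normally ends up cis to the donor group of a donor/acceptor carbene, and the third rests on the catalyst. Heating is required because the C1 methyl points inward in the boat, and any trans-divinylcyclopropane should also be converted at this temperature or slightly above.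

Step 5
Reactants: 9 hydroazulenone ester
Product: 10 trans-fused keto ester, methyl 6,8a-dimethyl-3-oxo-1,2,3,3a,4,5,8,8a-octahydroazulene-4-carboxylate (C1 Me β, H-5 α, CO2Me on C6 β)
Conditions: SmI2 (2.5 equiv), THF/MeOH, −78 °C
Reagents that add atoms: none
Why: electron-transfer conjugate reduction of the ene-1,4-dicarbonyl unit (the isolated C8=C9 alkene is inert), in which C6 is protonated first and the samarium enolate of the C4 ketone should then be protonated at C5 on the face opposite the C1 methyl, which stands nearly perpendicular to the enolate plane while C10 lies close to it, giving the trans ring fusion.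

Step 6
Reactants: 10 trans-fused keto ester
Product: 12 tricyclic γ-lactone (O4 β–C(=O)–C6; 4α-isopropyl, H-5 α, H-6 α, C8=C9), via hydroxy ester 11 (not isolated)
Conditions: iPrMgCl, CeCl3, THF, −78 °C to rt; aq. NH4Cl
Reagents that add atoms: isopropylmagnesium chloride, CC(C)[Mg]Cl
Why: organocerium 1,2-addition, which tolerates hindered, enolisable ketones without deprotonation or β-hydride reduction, should occur on the α face of the trans-fused cyclopentanone, opposite the axial C1 methyl and the C6 branch, setting C4 (isopropyl α, oxygen β), after which the β-alkoxide closes onto the cis-disposed C6 ester.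

Step 7
Reactants: 12 tricyclic γ-lactone
Product: 14 6α-hydroxy lactone, via potassium enolate 13 (not isolated)
Conditions: KN(SiMe3)2, THF, −78 °C; 2-(phenylsulfonyl)-3-phenyloxaziridine; AcOH quench
Reagents that add atoms: 2-(phenylsulfonyl)-3-phenyloxaziridine (Davis oxaziridine), O=S(=O)(c1ccccc1)N1OC1c1ccccc1
Why: the only acidic C–H of 12 is C6–H of the lactone, and its potassium enolate is hydroxylated by the Davis oxaziridine (electrophilic enolate oxidation), expected from the convex face, without touching the C8=C9 alkene.

Step 8
Reactants: 14 6α-hydroxy lactone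
Product: 15 6β-(hydroxymethyl)dauc-8-ene-4β,6α-diol (triol)
Conditions: LiAlH4, THF, 0 °C
Reagents that add atoms: none
Why: hydride reduction of the lactone to the primary alcohol frees the C4 tertiary alcohol and leaves the alkene and all stereocentres untouched.

Step 9
Reactants: 15 triol
Product: 16 4β-hydroxydauc-8-en-6-one (C1 Me β, H-5 α, 4α-isopropyl)
Conditions: NaIO4, THF/H2O, 0 °C to rt
Reagents that add atoms: none
Why: periodate glycol cleavage (Malaprade reaction) of the tertiary/primary 1,2-diol removes the former ester carbon as formaldehyde and leaves the C6 ketone under neutral conditions that spare the retro-aldol-prone β-hydroxy ketone and the C5 centre.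

Step 10
Reactants: 16 β-hydroxy ketone
Product: 17 dauc-8-ene-4β,6α-diol
Conditions: Me4NBH(OAc)3, MeCN/AcOH, −30 °C
Reagents that add atoms: none
Why: Evans–Saksena reduction, in which the acetoxyborohydride bound to the C4 β-hydroxyl delivers hydride intramolecularly to the β face of the C6 ketone and gives the 1,3-anti diol, that is the 6α-alcohol.

Step 11
Reactants: 17 diol
Product: 18 8α,9α-epoxydaucane-4β,6α-diol
Conditions: VO(acac)2 (5 mol%), t-BuOOH, CH2Cl2, 0 °C to rt
Reagents that add atoms: tert-butyl hydroperoxide, CC(C)(C)OO
Why: vanadium-catalysed epoxidation directed by the homoallylic C6 α-hydroxyl should deliver oxygen to the α face of C8=C9, the face that an undirected peracid would not be expected to choose.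

Step 12
Reactants: 18 epoxy diol
Product: 19 6-O-triethylsilyl ether of 18
Conditions: TESCl, imidazole, DMAP (cat.), DMF, rt
Reagents that add atoms: chlorotriethylsilane, CC[Si](Cl)(CC)CC
Why: the secondary C6 hydroxyl is silylated selectively because the tertiary C4 hydroxyl, flanked by isopropyl and the ring fusion, is far more hindered, and these non-acidic conditions spare the epoxide.

Step 13
Reactants: 20 vanillic acid
Product: 21 tert-butyldimethylsilyl 4-(tert-butyldimethylsilyloxy)-3-methoxybenzoate
Conditions: TBSCl (2.2 equiv), imidazole, DMF, rt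
Reagents that add atoms: tert-butyldimethylsilyl chloride, CC(C)(C)[Si](C)(C)Cl
Why: standard silylation of both the phenol and the carboxylic acid, which protects the phenol and provides a silyl ester that can be converted to the acid chloride without acid.

Step 14
Reactants: 21 bis-silylated vanillic acid
Product: 22 4-(tert-butyldimethylsilyloxy)-3-methoxybenzoyl chloride
Conditions: (COCl)2, DMF (cat.), CH2Cl2, 0 °C to rt
Reagents that add atoms: oxalyl chloride, O=C(Cl)C(=O)Cl
Why: the Vilsmeier-type chloroiminium reagent converts silyl esters directly into acid chlorides under neutral conditions, so the aryl silyl ether survives.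

Step 15
Reactants: 19 6-O-triethylsilyl ether; 22 4-(tert-butyldimethylsilyloxy)-3-methoxybenzoyl chloride
Product: 24 4-O-[4-(tert-butyldimethylsilyloxy)-3-methoxybenzoyl]-6-O-triethylsilyl-8α,9α-epoxydaucane-4β,6α-diol, via lithium alkoxide 23 (not isolated)
Conditions: n-BuLi (1.05 equiv), THF, −78 °C; then 22, −78 to 0 °C
Reagents that add atoms: none
Why: O-acylation of a pre-formed lithium alkoxide with an acid chloride is the usual way to esterify a hindered tertiary alcohol, and low temperature with the lithium counter-ion should suppress silyl migration and attack on the epoxide.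

Step 16
Reactants: 24 doubly silylated ester
Product: 25 8α,9α-epoxy-6α-hydroxydaucan-4β-yl 4-hydroxy-3-methoxybenzoate (target, CNP0315707.1)
Conditions: Bu4NF, AcOH, THF, 0 °C to rt
Reagents that add atoms: none
Why: buffered fluoride cleaves the aryl silyl ether and the secondary triethylsilyl ether in one operation, while the acetic acid buffer should prevent acyl migration from O4 to O6 and the epoxide is stable to fluoride.

**Compound list**

1 | methyl 4-oxobutanoate | COC(=O)CCC=O | starting material
2 | but-3-en-2-one (methyl vinyl ketone) | CC(=O)C=C | starting material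
3 | methyl 4,7-dioxooctanoate | COC(=O)CCC(=O)CCC(C)=O | intermediate
4 | methyl 2-(2-hydroxy-2-methyl-5-oxocyclopentyl)acetate (aldol adduct, both stereocentres lost on dehydration) | COC(=O)CC1C(=O)CCC1(C)O | intermediate
5 | methyl 2-(2-methyl-5-oxocyclopent-1-en-1-yl)acetate | COC(=O)CC1=C(C)CCC1=O | intermediate
6 | methyl 2-diazo-2-(2-methyl-5-oxocyclopent-1-en-1-yl)acetate | COC(=O)C(=[N+]=[N-])C1=C(C)CCC1=O | intermediate
7 | isoprene | C=CC(C)=C | starting material
8 | methyl (1S,2R)-2-ethenyl-2-methyl-1-(2-methyl-5-oxocyclopent-1-en-1-yl)cyclopropane-1-carboxylate | COC(=O)[C@@]1(C2=C(C)CCC2=O)C[C@]1(C)C=C | intermediate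
9 | methyl (8aR)-6,8a-dimethyl-3-oxo-1,2,3,5,8,8a-hexahydroazulene-4-carboxylate | COC(=O)C1=C2C(=O)CC[C@]2(C)CC=C(C)C1 | intermediate
10 | trans-fused keto ester (C1 Me β, H-5 α, CO2Me on C6 β) | O=C1CC[C@]2(C)CC=C(C)C[C@@H](C(=O)OC)[C@H]21 | intermediate
11 | 4β-hydroxy-4α-isopropyl ester (present as its metal alkoxide) | O[C@@]1(C(C)C)CC[C@]2(C)CC=C(C)C[C@@H](C(=O)OC)[C@H]21 | intermediate
12 | tricyclic γ-lactone (O4 β–C(=O)–C6, 4α-isopropyl, H-5 α, H-6 α) | O=C1O[C@@]2(C(C)C)CC[C@]3(C)CC=C(C)C[C@@H]1[C@H]32 | intermediate
13 | potassium enolate of 12 | [K+].[O-]C1O[C@@]2(C(C)C)CC[C@]3(C)CC=C(C)CC=1[C@H]32 | intermediate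
14 | 6α-hydroxy lactone | O=C1O[C@@]2(C(C)C)CC[C@]3(C)CC=C(C)C[C@]1(O)[C@H]32 | intermediate
15 | 6β-(hydroxymethyl)dauc-8-ene-4β,6α-diol | O[C@@]1(C(C)C)CC[C@]2(C)CC=C(C)C[C@@](O)(CO)[C@H]21 | intermediate
16 | 4β-hydroxydauc-8-en-6-one | O[C@@]1(C(C)C)CC[C@]2(C)CC=C(C)CC(=O)[C@H]21 | intermediate
17 | dauc-8-ene-4β,6α-diol | O[C@@]1(C(C)C)CC[C@]2(C)CC=C(C)C[C@H](O)[C@H]21 | intermediate
18 | 8α,9α-epoxydaucane-4β,6α-diol | O[C@@]1(C(C)C)CC[C@]2(C)C[C@@H]3O[C@]3(C)C[C@H](O)[C@H]21 | intermediate
19 | 6-O-triethylsilyl-8α,9α-epoxydaucane-4β,6α-diol | O[C@@]1(C(C)C)CC[C@]2(C)C[C@@H]3O[C@]3(C)C[C@H](O[Si](CC)(CC)CC)[C@H]21 | intermediate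
20 | vanillic acid | COc1cc(C(=O)O)ccc1O | starting material
21 | tert-butyldimethylsilyl 4-(tert-butyldimethylsilyloxy)-3-methoxybenzoate | COc1cc(C(=O)O[Si](C)(C)C(C)(C)C)ccc1O[Si](C)(C)C(C)(C)C | intermediate
22 | 4-(tert-butyldimethylsilyloxy)-3-methoxybenzoyl chloride | COc1cc(C(Cl)=O)ccc1O[Si](C)(C)C(C)(C)C | intermediate
23 | lithium 4-alkoxide of 19 | [Li+].[O-][C@@]1(C(C)C)CC[C@]2(C)C[C@@H]3O[C@]3(C)C[C@H](O[Si](CC)(CC)CC)[C@H]21 | intermediate
24 | 4-O-[4-(tert-butyldimethylsilyloxy)-3-methoxybenzoyl]-6-O-triethylsilyl-8α,9α-epoxydaucane-4β,6α-diol | COc1cc(C(=O)O[C@@]2(C(C)C)CC[C@]3(C)C[C@@H]4O[C@]4(C)C[C@H](O[Si](CC)(CC)CC)[C@H]32)ccc1O[Si](C)(C)C(C)(C)C | intermediate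
25 | 8α,9α-epoxy-6α-hydroxydaucan-4β-yl 4-hydroxy-3-methoxybenzoate (CNP0315707.1) | COc1cc(C(=O)O[C@@]2(C(C)C)CC[C@]3(C)C[C@@H]4O[C@]4(C)C[C@H](O)[C@H]32)ccc1O | target

**Step count**

Total: 16 steps. Longest linear sequence: 14 steps (steps 1–12, 15, 16); steps 13 and 14 prepare the acid chloride.

**Steps most likely to fail**

Step 4. The cross-conjugated ketone weakens the donor ability of the vinyl group, so the carbene may discriminate poorly between the two alkenes of isoprene and between its own two faces, and carbene dimerisation may compete. Should only the sense of induction be reversed, the enantiomeric catalyst would be used. The fallback masks the ketone so that the carbene is an ordinary cyclopentenyl donor/acceptor carbene. It sets out from 5: silyl-triflate-catalysed ketalisation with 1,2-bis(trimethylsilyloxy)ethane in CH2Cl2 at −78 °C would give methyl 2-(7-methyl-1,4-dioxaspiro[4.4]non-6-en-6-yl)acetate F1. Diazo transfer with p-ABSA and DBU would give the diazoacetate F2. The same Rh2(R-DOSP)4 reaction with isoprene would give the cis-divinylcyclopropane ketal F3 and, on heating, the cycloheptadiene ketal F4. PPTS in wet acetone would release the ketone, and the fallback comes back to the route at 9.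

Step 5. Protonation of the C4 enolate at C5 may show poor facial selectivity and give the cis ring fusion, which would then invert the sense of the isopropyl addition. The fallback sets C4 first and lets C5 settle later under thermodynamic control. It sets out from 9: Weitz–Scheffer epoxidation with t-BuOOH and DBU in CH2Cl2, the hydroperoxide adding at C6 of the doubly activated alkene, would give the 5α,6α-epoxy keto ester F5. iPrMgCl/CeCl3 would add to C4 opposite the C1 methyl, with lactonisation to the epoxy lactone F6. LiOH in aqueous THF would open the lactone to the lithium glycidate F7. Buffered acidification (pH 4–5, 50 °C) would bring about Darzens-type decarboxylative epoxide opening to the enol, which ketonises. C5, now α to the C6 ketone, can then equilibrate to the isomer with C6 trans to the isopropyl group, and the fallback comes back to the route at 16.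

Step 15. Acylation of the hindered tertiary alkoxide may be slow, so that the triethylsilyl group migrates from O6 to O4 and the acid chloride ends on O6. The fallback uses an ether on O6 that cannot migrate and a hydrogenolytic finish. It sets out from 18: NaH, BnBr and Bu4NI in DMF would give the 6-O-benzyl ether F8. Commercial 4-(benzyloxy)-3-methoxybenzoic acid with (COCl)2 and catalytic DMF would give 4-(benzyloxy)-3-methoxybenzoyl chloride F9. Deprotonation of F8 with n-BuLi (or KN(SiMe3)2 at higher temperature, now without risk of silyl transfer) and acylation with F9 would give the bis-benzyl ester F10. Hydrogenolysis over Pd/C in EtOAc, with no alkene left in the molecule, would remove both benzyl groups, and the fallback comes back to the route at 25.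

**Further compounds**

F1 | step 4 | methyl 2-(7-methyl-1,4-dioxaspiro[4.4]non-6-en-6-yl)acetate | COC(=O)CC1=C(C)CCC12OCCO2
F2 | step 4 | methyl 2-diazo-2-(7-methyl-1,4-dioxaspiro[4.4]non-6-en-6-yl)acetate | COC(=O)C(=[N+]=[N-])C1=C(C)CCC12OCCO2
F3 | step 4 | cis-divinylcyclopropane ketal (ethylene ketal of 8) | COC(=O)[C@@]1(C2=C(C)CCC23OCCO3)C[C@]1(C)C=C
F4 | step 4 | cycloheptadiene ketal (ethylene ketal of 9) | COC(=O)C1=C2C3(OCCO3)CC[C@]2(C)CC=C(C)C1
F5 | step 5 | 5α,6α-epoxy keto ester (epoxide of 9) | O=C1CC[C@]2(C)CC=C(C)C[C@]3(C(=O)OC)O[C@@]321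
F6 | step 5 | 5α,6α-epoxy γ-lactone (4α-isopropyl, O4 β) | O=C1O[C@@]2(C(C)C)CC[C@]3(C)CC=C(C)C[C@@]14O[C@@]432
F7 | step 5 | lithium 5α,6α-epoxy-4β-hydroxy-6-carboxylate (glycidate) | O[C@@]1(C(C)C)CC[C@]2(C)CC=C(C)C[C@]3(C(=O)[O-])O[C@@]321.[Li+]
F8 | step 15 | 6-O-benzyl-8α,9α-epoxydaucane-4β,6α-diol | O[C@@]1(C(C)C)CC[C@]2(C)C[C@@H]3O[C@]3(C)C[C@H](OCc4ccccc4)[C@H]21
F9 | step 15 | 4-(benzyloxy)-3-methoxybenzoyl chloride | COc1cc(C(Cl)=O)ccc1OCc1ccccc1
F10 | step 15 | 4-O-[4-(benzyloxy)-3-methoxybenzoyl]-6-O-benzyl-8α,9α-epoxydaucane-4β,6α-diol | COc1cc(C(=O)O[C@@]2(C(C)C)CC[C@]3(C)C[C@@H]4O[C@]4(C)C[C@H](OCc4ccccc4)[C@H]32)ccc1OCc1ccccc1
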